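**Retrosynthetic overview**
- Target 10 ← amino acid 9 ← ester 8: the C2 bromine replaces a C2 carboxyl group by ipso-bromodecarboxylation after saponification.
- 8 ← 7 ← 6: the C3 CH2NMe2 arm comes from a Mannich reaction while the ester blocks C2; N1 is methylated before that.
- 6 ← 4: the pyrrole ring is the only ring formed, closed onto the purchased benzene ring by nitrene C–H amination that makes N1–C7a.
- 4 ← 1 + 2: aldol condensation of the dibromobenzaldehyde with the azidoacetate.
- Feature used: C7a, flanked by the unsubstituted C7–H, is a plain aryl C–H carbon in the precursor, and the C2 bromine of the pyrrole ring sits where an azidoacrylate delivers its ester carbon, so the ester is a placeholder for that bromine.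

Key step: step 2

Assumption: ring closure of the nitrene is taken to occur mainly at the ortho C–H remote from the 3-bromine; the route is written for that isomer, and any 6,7-dibromo isomer is removed at the stage of compound 6.

Step 1
Reactants: 1 3,4-dibromobenzaldehyde; 2 methyl azidoacetate
Product: 4 methyl (Z)-2-azido-3-(3,4-dibromophenyl)acrylate, via azido aldol adduct 3 (not isolated)
Conditions: NaOMe (4 equiv), 2 (4 equiv), MeOH, −10 °C to 0 °C; then ice/aq NH4Cl, solid filtered and kept cold and dark
Reagents that add atoms: none
Why: Aldol (Knoevenagel-type) condensation of the azidoacetate enolate with the non-enolisable aldehyde, followed by E1cB loss of hydroxide from adduct 3, is the standard first stage of the Hemetsberger–Knittel sequence and should give the (Z)-azidocinnamate with the aryl group trans to the ester; methoxide in methanol rules out ester scrambling and the low temperature protects the azido ester.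

Step 2
Reactants: 4 methyl (Z)-2-azido-3-(3,4-dibromophenyl)acrylate
Product: 6 methyl 5,6-dibromo-1H-indole-2-carboxylate, via 2H-azirine 5 (not isolated)
Conditions: xylene, 140 °C, about 0.05 M, 4 added slowly as a solution to the refluxing solvent; cool, crystallise (recrystallise if the 6,7-dibromo isomer is present)
Reagents that add atoms: none
Why: Heating expels dinitrogen from the vinyl azide to give 2H-azirine 5, which opens reversibly to the singlet vinyl nitrene; the nitrene nitrogen bonds to the ortho carbon of the arene in a 6π (1,5-) electrocyclisation and a hydrogen shift restores aromaticity. This is the Hemetsberger–Knittel indole synthesis, a thermal vinyl-nitrene C–H amination. The only ring closed is the five-membered pyrrole ring, formed through N1–C7a bond formation by that 1,5-electrocyclisation onto the benzene ring. No stereocentre is created. The step needs regioselectivity between the two ortho C–H positions of the 3,4-dibromophenyl ring: closure at C6–H, para to the 3-bromine and unhindered, leads to the 5,6-dibromoindole and should be preferred over closure at C2–H, which is flanked by bromine and would lead to the 6,7-dibromo isomer. The aryl C–Br bonds and the ester should be inert under these metal-free thermal conditions.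

Step 3
Reactants: 6 methyl 5,6-dibromo-1H-indole-2-carboxylate
Product: 7 methyl 5,6-dibromo-1-methyl-1H-indole-2-carboxylate
Conditions: MeI (1.5 equiv), K2CO3 (2 equiv), DMF, rt
Reagents that add atoms: iodomethane, CI
Why: The indole N–H, acidified by the C2 ester, is deprotonated by carbonate and the anion is methylated in an SN2 N-alkylation that leaves the ester and the aryl bromides untouched.

Step 4
Reactants: 7 methyl 5,6-dibromo-1-methyl-1H-indole-2-carboxylate
Product: 8 methyl 5,6-dibromo-3-[(dimethylamino)methyl]-1-methyl-1H-indole-2-carboxylate
Conditions: CH2=NMe2+ I− (1.5 equiv), MeCN, 80 °C; then aq NaHCO3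
Reagents that add atoms: dimethylmethyleneiminium iodide (Eschenmoser's salt), C=[N+](C)C.[I-]
Why: Mannich-type electrophilic aromatic substitution in which the preformed iminium ion attacks C3, the only free and the most nucleophilic position of the pyrrole ring because C2 is blocked by the ester.

Step 5
Reactants: 8 methyl 5,6-dibromo-3-[(dimethylamino)methyl]-1-methyl-1H-indole-2-carboxylate
Product: 9 5,6-dibromo-3-[(dimethylamino)methyl]-1-methyl-1H-indole-2-carboxylic acid (isolated as the inner salt)
Conditions: LiOH·H2O (3 equiv), THF/MeOH/H2O, 50 °C; then 1 M HCl to pH 6–7, solid filtered and dried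
Reagents that add atoms: lithium hydroxide, [Li+].[OH-]; water, O
Why: Saponification (BAc2 ester hydrolysis) of the methyl ester; the N-methylated gramine has no N–H and so cannot eliminate dimethylamine under base, and neutralisation to the isoelectric point should deliver the amino acid as its inner salt.

Step 6
Reactants: 9 5,6-dibromo-3-[(dimethylamino)methyl]-1-methyl-1H-indole-2-carboxylic acid
Product: 10 2,5,6-tribromo-1-methylgramine [1-(2,5,6-tribromo-1-methyl-1H-indol-3-yl)-N,N-dimethylmethanamine]
Conditions: NBS (1.05 equiv), DMF, 0 °C to rt, dark, anhydrous; then aq Na2S2O3/NaHCO3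
Reagents that add atoms: N-bromosuccinimide, O=C1CCC(=O)N1Br
Why: Ipso-bromodecarboxylation (halodecarboxylation of an electron-rich heteroaromatic acid), in which electrophilic bromine adds to the pyrrole ring, ends on C2 and the carboxylate leaves as CO2 in place of a proton, while the side-chain nitrogen, held as the ammonium of the inner salt, is shielded from N-bromination and from retro-Mannich loss of the aminomethyl group.

**Compound list**
1 | 3,4-dibromobenzaldehyde | O=Cc1ccc(Br)c(Br)c1 | starting material
2 | methyl azidoacetate | COC(=O)CN=[N+]=[N-] | starting material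
3 | methyl 2-azido-3-(3,4-dibromophenyl)-3-hydroxypropanoate (aldol adduct, racemic diastereomer mixture, not isolated) | COC(=O)C(N=[N+]=[N-])C(O)c1ccc(Br)c(Br)c1 | intermediate
4 | methyl (Z)-2-azido-3-(3,4-dibromophenyl)acrylate | COC(=O)/C(N=[N+]=[N-])=C/c1ccc(Br)c(Br)c1 | intermediate
5 | methyl 2-(3,4-dibromophenyl)-2H-azirine-3-carboxylate (racemic, not isolated) | COC(=O)C1=NC1c1ccc(Br)c(Br)c1 | intermediate
6 | methyl 5,6-dibromo-1H-indole-2-carboxylate | COC(=O)c1cc2cc(Br)c(Br)cc2[nH]1 | intermediate
7 | methyl 5,6-dibromo-1-methyl-1H-indole-2-carboxylate | COC(=O)c1cc2cc(Br)c(Br)cc2n1C | intermediate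
8 | methyl 5,6-dibromo-3-[(dimethylamino)methyl]-1-methyl-1H-indole-2-carboxylate | COC(=O)c1c(CN(C)C)c2cc(Br)c(Br)cc2n1C | intermediate
9 | 5,6-dibromo-3-[(dimethylamino)methyl]-1-methyl-1H-indole-2-carboxylic acid | CN(C)Cc1c(C(=O)O)n(C)c2cc(Br)c(Br)cc12 | intermediate
10 | 2,5,6-tribromo-1-methylgramine | CN(C)Cc1c(Br)n(C)c2cc(Br)c(Br)cc12 | target

**Step count**
Total steps: 6. Longest linear sequence: 6 steps (1 → 10).

**Steps most likely to fail**

Step 2. The nitrene may close onto the ortho position beside the 3-bromine to a comparable extent, so that regiocontrol is poor and the wanted isomer is hard to purify; intermolecular nitrene reactions may also cause tarring if the azide accumulates. The fallback sets out from 1 and forms N1–C2 instead of N1–C7a, so no regiochemical choice remains. Nitration of 1 (HNO3/H2SO4, 0 °C) should place the nitro group ortho to the formyl group and para to the 3-bromine, giving 4,5-dibromo-2-nitrobenzaldehyde F1. Wittig olefination with Ph3P=CHCO2Me (toluene, rt) should give methyl (E)-3-(4,5-dibromo-2-nitrophenyl)acrylate F2. Cadogan–Sundberg reductive cyclisation of F2 (PPh3, o-dichlorobenzene, 180 °C) should then close the pyrrole ring. The fallback returns to the route at 6.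

Step 6. Electrophilic bromine may attack C3 with expulsion of the aminomethyl arm, or oxidise the tertiary amine, or the decarboxylation may lag and allow over-bromination. The fallback sets out from 9 and reverses the polarity, making C2 the nucleophile so that no free electrophilic bromine meets the gramine. Protodecarboxylation (Ag2CO3 cat., AcOH, DMSO, 120 °C) should give 5,6-dibromo-1-methylgramine F3. Deprotonative magnesiation at C2 with TMPMgCl·LiCl (THF, 0 °C to rt) is expected to be directed by N1 and the side-chain amine and to tolerate the aryl bromides, giving 2-(chloromagnesio)-5,6-dibromo-1-methylgramine F4 in the flask. Quenching with 1,2-dibromo-1,1,2,2-tetrachloroethane should install the bromine. The fallback returns to the route at 10.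

Step 4. Substitution at C3 may stall because the ring is deactivated by the ester and two bromines, leaving unreacted 7. The fallback sets out from 7 and uses a stronger electrophile followed by a separate C–N bond formation. Vilsmeier–Haack formylation (POCl3, DMF, 0 °C to 80 °C; aq NaOAc) should give methyl 5,6-dibromo-3-formyl-1-methyl-1H-indole-2-carboxylate F5. Reductive amination (Me2NH in THF, NaBH(OAc)3, AcOH, 1,2-dichloroethane, rt) should then give the amine. The fallback returns to the route at 8.

**Further compounds**
F1 | step 2 | 4,5-dibromo-2-nitrobenzaldehyde | O=Cc1cc(Br)c(Br)cc1[N+](=O)[O-]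
F2 | step 2 | methyl (E)-3-(4,5-dibromo-2-nitrophenyl)acrylate | COC(=O)/C=C/c1cc(Br)c(Br)cc1[N+](=O)[O-]
F3 | step 6 | 5,6-dibromo-1-methylgramine [1-(5,6-dibromo-1-methyl-1H-indol-3-yl)-N,N-dimethylmethanamine] | CN(C)Cc1cn(C)c2cc(Br)c(Br)cc12
F4 | step 6 | 2-(chloromagnesio)-5,6-dibromo-1-methylgramine (not isolated) | CN(C)Cc1c([Mg]Cl)n(C)c2cc(Br)c(Br)cc12
F5 | step 4 | methyl 5,6-dibromo-3-formyl-1-methyl-1H-indole-2-carboxylate | COC(=O)c1c(C=O)c2cc(Br)c(Br)cc2n1C
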